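The butenolide ring (O1, C2–C5) is opened to a cis keto acid whose C3=C4 bond comes from one alkyne. The key step exploits that ring carbon C3 carries the carbinol carbon C1′ and neighbours the bromine-bearing C4: a catalytic asymmetric bromo-aldol coupling of a ynoate with butanal and a bromide source forms C4–Br and C3–C1′, fixes the tetrasubstituted alkene geometry and sets (R)-C1′ in one operation, closing no ring. The precursor is a propiolate carrying C5 as a dioxolane-masked ketone with the C6 methyl; its ester is tert-butyl, so that acid later frees acid and ketone while the acetate survives. Lactonisation, dehydration and iodination at C6 finish the route.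

Key step: step 4

Remark: the catalyst antipode named in step 4 is the one expected from the usual aldehyde-binding model; it is to be confirmed by Mosher ester analysis of the first batch of 12, and the other antipode is equally accessible.

Step 1
Reactants: 1 4-(trimethylsilyl)but-3-yn-2-one; 2 ethylene glycol
Product: 3 2-methyl-2-[(trimethylsilyl)ethynyl]-1,3-dioxolane
Conditions: HOCH2CH2OH, p-TsOH (cat.), toluene, reflux, Dean–Stark
Reagents that add atoms: ethylene glycol (OCCO)
Why: Acid-catalysed ketalisation with azeotropic removal of water, in which the silyl cap keeps the diol from adding in conjugate fashion to the alkyne terminus.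

Step 2
Reactants: 3 2-methyl-2-[(trimethylsilyl)ethynyl]-1,3-dioxolane
Product: 4 2-ethynyl-2-methyl-1,3-dioxolane
Conditions: K2CO3 (cat.), MeOH, rt
Reagents that add atoms: none
Why: Methoxide-induced protodesilylation of an alkynylsilane, to which the base-stable ketal is inert (the product is volatile and should be concentrated with care).

Step 3
Reactants: 4 2-ethynyl-2-methyl-1,3-dioxolane; 5 di-tert-butyl dicarbonate
Product: 7 tert-butyl 3-(2-methyl-1,3-dioxolan-2-yl)prop-2-ynoate, via lithium acetylide 6 (not isolated)
Conditions: n-BuLi, THF, −78 °C; then added to Boc2O, −78 → 0 °C; NH4Cl quench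
Reagents that add atoms: di-tert-butyl dicarbonate (CC(C)(C)OC(=O)OC(=O)OC(C)(C)C)
Why: Deprotonation of the terminal alkyne and alkoxycarbonylation of the acetylide with Boc2O, with inverse addition so that the acetylide does not attack the ynoate formed.

Step 4
Reactants: 7 tert-butyl 3-(2-methyl-1,3-dioxolan-2-yl)prop-2-ynoate; 8 butanal; 9 bromotrimethylsilane
Product: 12 tert-butyl (R,E)-3-bromo-2-(1-hydroxybutyl)-3-(2-methyl-1,3-dioxolan-2-yl)prop-2-enoate, via β-bromo silyl allenolate 10 (not isolated), via O-trimethylsilyl aldol 11 (not isolated)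
Conditions: TMSBr, (S)-o-tolyl-oxazaborolidinium triflimide (20 mol%), CH2Cl2, −78 °C; then 1 M HCl, THF, 0 °C
Reagents that add atoms: butanal (CCCC=O); bromotrimethylsilane (C[Si](C)(C)Br)
Why: Bromide from TMSBr adds to the alkyne carbon that bears the dioxolane (the only position conjugate to the ester) while silicon caps the ester oxygen, giving allenolate 10; its central carbon then attacks butanal held on the cationic boron catalyst in an open Mukaiyama-type transition state, silicon passes to the new alkoxide (11), and cold dilute acid frees alcohol 12. The closest known reaction type is the halosilane-mediated β-halo Morita–Baylis–Hillman (halo-aldol) three-component coupling of propiolates and ynones with aldehydes under chiral oxazaborolidinium catalysis. No ring is closed. The C1′ centre is set by the catalyst: the aldehyde is fixed on boron by a formyl C–H···O contact and one of its faces is covered by a catalyst aryl group, so the allenolate should add to the Si face and give R. The alkene must form with the ester cis to the dioxolane carbon (E), which should follow from the aldehyde approaching the allenolate in the plane of the C4 substituents past bromine and not past the quaternary dioxolane carbon. Masking the ketone as the ketal secures both the site of bromide addition and butanal as the only electrophile.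

Step 5
Reactants: 12 tert-butyl (R,E)-3-bromo-2-(1-hydroxybutyl)-3-(2-methyl-1,3-dioxolan-2-yl)prop-2-enoate; 13 acetic anhydride
Product: 14 tert-butyl (R,E)-2-[1-(acetyloxy)butyl]-3-bromo-3-(2-methyl-1,3-dioxolan-2-yl)prop-2-enoate
Conditions: Ac2O, pyridine, DMAP (cat.), CH2Cl2, 0 °C → rt
Reagents that add atoms: acetic anhydride (CC(=O)OC(C)=O)
Why: Standard O-acylation of a secondary alcohol that breaks no bond to C1′, while the fully substituted C4 disfavours SN2′ attack of the amine, so the configuration is kept.

Step 6
Reactants: 14 tert-butyl (R,E)-2-[1-(acetyloxy)butyl]-3-bromo-3-(2-methyl-1,3-dioxolan-2-yl)prop-2-enoate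
Product: 16 (1R)-1-(4-bromo-5-hydroxy-5-methyl-2-oxo-2,5-dihydrofuran-3-yl)butyl acetate (both C5 epimers), via open-chain keto acid 15 (not isolated)
Conditions: TFA/H2O (9:1), 0 °C → rt
Reagents that add atoms: water (O)
Why: Acidolysis of the tert-butyl ester and acid hydrolysis of the dioxolane give the cis keto acid, which closes to its cyclic pseudo-acid by ring–chain tautomerism, under conditions that a secondary acetate tolerates.

Step 7
Reactants: 16 (1R)-1-(4-bromo-5-hydroxy-5-methyl-2-oxo-2,5-dihydrofuran-3-yl)butyl acetate
Product: 17 (R)-1-(4-bromo-5-methylidene-2-oxo-2,5-dihydrofuran-3-yl)butyl acetate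
Conditions: P2O5, CH2Cl2, reflux; used at once
Reagents that add atoms: none
Why: Dehydration of a 5-hydroxy-5-methylbutenolide through its acyloxycarbenium ion, which can lose a proton only from the methyl group because C4 bears no hydrogen, a known entry to 5-methylene-2(5H)-furanones.

Step 8
Reactants: 17 (R)-1-(4-bromo-5-methylidene-2-oxo-2,5-dihydrofuran-3-yl)butyl acetate; 18 iodine monochloride
Product: 20 (R)-1-[(5Z)-4-bromo-5-(iodomethylidene)-2-oxo-2,5-dihydrofuran-3-yl]butyl acetate, via 5-chloro-5-(iodomethyl) lactone 19 (not isolated)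
Conditions: ICl, CH2Cl2, −78 → 0 °C; then Et3N, 0 °C
Reagents that add atoms: iodine monochloride (ClI)
Why: Halogenation–dehydrohalogenation of the exocyclic enol-lactone alkene as known for 5-methylene furanones, with iodine adding to the terminal carbon and chloride to the oxygen-stabilised C5, and loss of HCl placing iodine on the side of the ring oxygen (Z), away from the C4 bromine.

Compound list
1 | 4-(trimethylsilyl)but-3-yn-2-one | CC(=O)C#C[Si](C)(C)C | starting material
2 | ethylene glycol (ethane-1,2-diol) | OCCO | starting material
3 | 2-methyl-2-[(trimethylsilyl)ethynyl]-1,3-dioxolane | C[Si](C)(C)C#CC1(C)OCCO1 | intermediate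
4 | 2-ethynyl-2-methyl-1,3-dioxolane | C#CC1(C)OCCO1 | intermediate
5 | di-tert-butyl dicarbonate | CC(C)(C)OC(=O)OC(=O)OC(C)(C)C | starting material
6 | lithium (2-methyl-1,3-dioxolan-2-yl)ethynide | [Li]C#CC1(C)OCCO1 | intermediate
7 | tert-butyl 3-(2-methyl-1,3-dioxolan-2-yl)prop-2-ynoate | CC(C)(C)OC(=O)C#CC1(C)OCCO1 | intermediate
8 | butanal | CCCC=O | starting material
9 | bromotrimethylsilane | C[Si](C)(C)Br | starting material
10 | 2-[1-bromo-3-tert-butoxy-3-(trimethylsilyloxy)propa-1,2-dien-1-yl]-2-methyl-1,3-dioxolane (silyl allenolate, axis not controlled) | CC(C)(C)OC(O[Si](C)(C)C)=C=C(Br)C1(C)OCCO1 | intermediate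
11 | tert-butyl (R,E)-3-bromo-3-(2-methyl-1,3-dioxolan-2-yl)-2-[1-(trimethylsilyloxy)butyl]prop-2-enoate | CCC[C@@H](O[Si](C)(C)C)/C(C(=O)OC(C)(C)C)=C(Br)/C1(C)OCCO1 | intermediate
12 | tert-butyl (R,E)-3-bromo-2-(1-hydroxybutyl)-3-(2-methyl-1,3-dioxolan-2-yl)prop-2-enoate (ester cis to the dioxolane carbon, bromine cis to the carbinol) | CCC[C@@H](O)/C(C(=O)OC(C)(C)C)=C(Br)/C1(C)OCCO1 | intermediate
13 | acetic anhydride | CC(=O)OC(C)=O | starting material
14 | tert-butyl (R,E)-2-[1-(acetyloxy)butyl]-3-bromo-3-(2-methyl-1,3-dioxolan-2-yl)prop-2-enoate | CCC[C@@H](OC(C)=O)/C(C(=O)OC(C)(C)C)=C(Br)/C1(C)OCCO1 | intermediate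
15 | (R,E)-2-[1-(acetyloxy)butyl]-3-bromo-4-oxopent-2-enoic acid (carboxyl cis to the acetyl group) | CCC[C@@H](OC(C)=O)/C(C(=O)O)=C(Br)/C(C)=O | intermediate
16 | (1R)-1-(4-bromo-5-hydroxy-5-methyl-2-oxo-2,5-dihydrofuran-3-yl)butyl acetate (both C5 epimers) | CCC[C@@H](OC(C)=O)C1=C(Br)C(C)(O)OC1=O | intermediate
17 | (R)-1-(4-bromo-5-methylidene-2-oxo-2,5-dihydrofuran-3-yl)butyl acetate | CCC[C@@H](OC(C)=O)C1=C(Br)C(=C)OC1=O | intermediate
18 | iodine monochloride | ClI | starting material
19 | (1R)-1-[4-bromo-5-chloro-5-(iodomethyl)-2-oxo-2,5-dihydrofuran-3-yl]butyl acetate (both C5 epimers) | CCC[C@@H](OC(C)=O)C1=C(Br)C(Cl)(CI)OC1=O | intermediate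
20 | (R)-1-[(5Z)-4-bromo-5-(iodomethylidene)-2-oxo-2,5-dihydrofuran-3-yl]butyl acetate | CCC[C@@H](OC(C)=O)C1=C(Br)/C(=C/I)OC1=O | target

Total step count: 8. Longest linear sequence: 8 steps (1 → 20).

Steps most likely to fail

1. Step 4. Bromide may add too slowly to the β-branched, ketal-flanked alkyne at the temperature where the chiral catalyst is selective. Silyl-catalysed background aldol addition and opening of the dioxolane could then compete and erode the enantioselectivity. The fallback separates C–C bond formation from stereocontrol; it sets out from 7 and returns at 12. Compound 7, butanal and MgBr2·OEt2 (Lewis acid and bromide source of the achiral halo-aldol, CH2Cl2, 0 °C) should give the racemic alcohol tert-butyl (E)-3-bromo-2-(1-hydroxybutyl)-3-(2-methyl-1,3-dioxolan-2-yl)prop-2-enoate F1. Dess–Martin oxidation would then give the enone tert-butyl (E)-3-bromo-2-butanoyl-3-(2-methyl-1,3-dioxolan-2-yl)prop-2-enoate F2. Corey–Bakshi–Shibata reduction with the (S)-methyl oxazaborolidine and catecholborane (toluene, −78 °C), in which the tetrasubstituted alkenyl group acts as the large substituent, should deliver (R)-12.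

2. Step 8. The addition–elimination may go astray in three ways: base-induced loss of iodine from the adduct back to the alkene, attack of the amine at the vinylic C4–Br position, or incomplete control of the exocyclic geometry. The fallback places iodine on C6 before the exocyclic alkene exists; it sets out from 16 and returns at 20. Through its open keto-acid tautomer, 16 would be iodinated at the methyl ketone (NIS, TsOH cat., MeCN) to give (1R)-1-[4-bromo-5-hydroxy-5-(iodomethyl)-2-oxo-2,5-dihydrofuran-3-yl]butyl acetate F3. Dehydration of F3 with P2O5 in CH2Cl2, the cyclodehydration known for halogenated levulinic acids, should then give 20 with the less crowded Z alkene.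

3. Step 6. Hydrolysis of the electron-poor dioxolane may be slow, so that the acid strength or time needed begins to cleave the acetate. The fallback unmasks before acetylation; it sets out from 12 and returns at 17. Alcohol 12 would be treated with stronger aqueous acid (2 M HCl, THF, 50 °C), which has no acetate to harm, to give 4-bromo-5-hydroxy-3-[(1R)-1-hydroxybutyl]-5-methylfuran-2(5H)-one F4. Acetic anhydride with catalytic H2SO4, the classical cyclodehydration of β-acylacrylic acids, would acetylate both hydroxyl groups to (1R)-1-[5-(acetyloxy)-4-bromo-5-methyl-2-oxo-2,5-dihydrofuran-3-yl]butyl acetate F5. F5 should lose acetic acid from C5 under the same acidic conditions to give 17.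

Further compounds
F1 | step 4 | tert-butyl (E)-3-bromo-2-(1-hydroxybutyl)-3-(2-methyl-1,3-dioxolan-2-yl)prop-2-enoate (racemic) | CCCC(O)/C(C(=O)OC(C)(C)C)=C(Br)/C1(C)OCCO1
F2 | step 4 | tert-butyl (E)-3-bromo-2-butanoyl-3-(2-methyl-1,3-dioxolan-2-yl)prop-2-enoate | CCCC(=O)/C(C(=O)OC(C)(C)C)=C(Br)/C1(C)OCCO1
F3 | step 8 | (1R)-1-[4-bromo-5-hydroxy-5-(iodomethyl)-2-oxo-2,5-dihydrofuran-3-yl]butyl acetate (both C5 epimers) | CCC[C@@H](OC(C)=O)C1=C(Br)C(O)(CI)OC1=O
F4 | step 6 | 4-bromo-5-hydroxy-3-[(1R)-1-hydroxybutyl]-5-methylfuran-2(5H)-one (both C5 epimers) | CCC[C@@H](O)C1=C(Br)C(C)(O)OC1=O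
F5 | step 6 | (1R)-1-[5-(acetyloxy)-4-bromo-5-methyl-2-oxo-2,5-dihydrofuran-3-yl]butyl acetate (both C5 epimers) | CCC[C@@H](OC(C)=O)C1=C(Br)C(C)(OC(C)=O)OC1=O
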